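The constants used here were set for the occasion; what happens was integrated by code.

The flask held 0.0360 M of nucleophile against 0.024 M of electrophile, more of the first, and I doubted that this excess would reach the electrophile.

electrophile 0.024 M; nucleophile 0.0360 M; buffer base 0.0720 M; buffer acid 2.40 mM; time 2.5 d

    electrophile + nucleophile → acid + target + leaving group (k1 = 5.50 M⁻¹ h⁻¹)
    protonated nucleophile ⇌ nucleophile + acid, settled at all times (K2 = 3.2 × 10⁻¹⁰ M)
    buffer acid ⇌ buffer base + acid, settled at all times (K3 = 1.0 × 10⁻⁶ M)
    2 nucleophile → self-condensation product (k4 = 28.3 M⁻¹ h⁻¹)
    2 electrophile → homo dimer (k5 = 0.0177 M⁻¹ h⁻¹)

- part of the electrophile that has reacted at 2.5 d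
- pH of the solution at 2.5 d

- acid is the free proton; pH is minus the decimal logarithm of its molar concentration
- percent here means electrophile units held: one homo dimer counts as two
- where a step has two of a species, its rate is k times that concentration squared, and two are used at each turn
- run time (flask): 2.5 d

The nucleophile binds acid far more tightly than the buffer base does, with 3.2 × 10⁻¹⁰ M against 1.0 × 10⁻⁶ M, so I let it strip the buffer acid first, leaving 93.3% of its charge free. Each coupling then cost two nucleophile, one consumed and one protonated. Since the electrophile's half-life by coupling alone, with the other concentrations as charged, was 0.15 d, shorter than the 2.5 d run, my first estimate was 70.0% of the electrophile reacted.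

That estimate ignored self-condensation. At the start, the selectivity factor, self-condensation over coupling, was 7.20. So I divided the coupling rate by the total loss of free nucleophile and integrated down to zero free nucleophile, holding the electrophile at its charge. This gave 20.5%. I call this the burst share: the fraction of charged electrophile coupled while the free nucleophile lasts.

But the electrophile falls during the burst. Holding it at its mean level gave 19.2%, and I carried that lower share forward. The protonated nucleophile is also a reserve. Taking buffer acid back at its charge, a rough level that implied pH 7.48, I reckoned a further 2.22% of coupling from it. I put homo dimer at 3.33%. My total was 24.7%.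

The forecast gave 26% (23% to 30%) and pH 7.55 (7.4 to 7.75), on the ground that “only about a fifth of the electrophile couples early”. Both its numbers stood above mine.

The flask gave 25.5% and pH 7.65, inside both forecast ranges. Its target stood at 22.4%, against the burst share of 20.5%, or 19.2% with the electrophile's fall counted. The neighbouring flask had 0.0090 M of nucleophile, and there the same reckoning gave a burst share of 8.57%, or 8.44% with the fall counted, a reserve term of 1.40% and homo dimer of 4.27%, together 14.1%. That neighbouring flask ended with 15.1% reacted, 11.0% as target and 0.69% of its nucleophile free.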